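**Retrosynthetic overview**
1. Target 21 ⇐ 18. The C6–O bond is made last by Fleming–Tamao oxidation of a CH2SiMe2Ph group carried as a masked CH2OH. C17 comes from a formaldehyde aldol at C16.
2. Ring D ⇐ Pd(II) enol-silane/alkene closure (C16–C13) on the cyclohexene of 13, followed by saturation of the alkene.
3. Ring C ⇐ Diels–Alder reaction of butadiene with the α-acetyl-α,β-unsaturated spiro-δ-lactone 11 (sets C8 and C9).
4. Key step: ring B ⇐ the acyl C7–O(20) lactone bond. It is closed in a [3+3] annulation of hydroxy ketone 7 with ethoxymethylene acetoacetate 8 (sets C10).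
5. Ring A ⇐ 4,4-dimethylcyclohexenone by dehydrogenation, then catalytic asymmetric conjugate addition with formaldehyde aldol trapping (sets C5). The rings are formed in the order A → B → C → D.

Assumption: atom labels are ent-kaurane numbers. These are C1 ketone, C2=C3, C4 CMe2, C5–C6H2OH, C10 spiro centre, C20H2–O–C7(=O), C8 quaternary, C9, C11–C14 in ring C, C15 ketone and C16–C17H2OH. Formaldehyde is used as the monomer obtained by cracking paraformaldehyde.

**Step 1**
Reactants: 1 4,4-dimethylcyclohex-2-en-1-one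
Product: 2 4,4-dimethylcyclohexa-2,5-dien-1-one
Conditions: DDQ (1.3 equiv), 1,4-dioxane, reflux
Reagents that add atoms: none
Why: DDQ dehydrogenation (hydride abstraction from the dienol, then proton loss) is the standard entry to cross-conjugated 4,4-disubstituted cyclohexadienones, and no stereocentre is formed.

**Step 2**
Reactants: 2 4,4-dimethylcyclohexa-2,5-dien-1-one; 3 (chloromethyl)dimethyl(phenyl)silane; 4 formaldehyde
Product: 7 (5S,6R)-5-{[dimethyl(phenyl)silyl]methyl}-6-(hydroxymethyl)-4,4-dimethylcyclohex-2-en-1-one, via silylmethyl Grignard reagent 5 (not isolated), via chloromagnesium dienolate 6 (not isolated)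
Conditions: Mg, Et2O, reflux (3 → 5); CuBr·SMe2 (5 mol %), TaniaPhos-type ferrocenyl diphosphine (6 mol %, the enantiomer that gives the 5S adduct), 2, Et2O, −60 °C; 4 in THF, −78 °C; aq NH4Cl
Reagents that add atoms: (chloromethyl)dimethyl(phenyl)silane 3 ClC[Si](C)(C)c1ccccc1; formaldehyde 4 C=O
Why: Copper/diphosphine-catalysed asymmetric conjugate addition of a primary Grignard reagent desymmetrises the prochiral dienone, with the ligand choosing one enantiotopic enone face and so setting C5, and the regiodefined magnesium enolate undergoes an aldol addition to formaldehyde anti to the new side chain (C10 trans here, re-made in step 3).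

**Step 3**
Reactants: 7 (5S,6R)-hydroxy ketone; 8 ethyl 2-(ethoxymethylene)-3-oxobutanoate
Product: 11 (6S,11R)-4-acetyl-11-{[dimethyl(phenyl)silyl]methyl}-10,10-dimethyl-2-oxaspiro[5.5]undeca-4,8-diene-3,7-dione, via dilithio O,C-dianion 9 (not isolated), via open-chain hydroxy alkylidene acetoacetate 10 (not isolated)
Conditions: LDA (2.15 equiv), THF, −78 °C; 8 (1.1 equiv), −78 °C, 30 min; AcOH (2.5 equiv), −78 °C; solvent switch, TsOH·H2O (10 mol %), PhMe, 60 °C
Reagents that add atoms: ethyl 2-(ethoxymethylene)-3-oxobutanoate 8 CCOC=C(C(C)=O)C(=O)OCC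
Why: Proposed new method: a formal [3+3] lactone annulation of a β-hydroxy-ketone C,O-dianion with an alkoxymethylene acetoacetate, in which the second lithiation (C10–H, the only enolisable position) is safe because the dianion can neither lose Li2O (E1cB) nor undergo retro-aldol cleavage, the last-formed and most basic site C10 attacks the vinylogous-carbonate carbon C9 by addition–elimination from the face anti to the C5 silylmethyl arm (sets the C10 quaternary centre with C20 cis to C6), the cold acid quench prevents alkoxide retro-aldol, and acid-catalysed attack of the C20 hydroxyl on the ester lying cis to C10 forms the acyl C7–O bond and closes ring B irreversibly while the E/Z isomers equilibrate through reversible conjugate addition of ethanol; the closest known reaction types are the Fráter–Seebach dianion alkylation and the addition–elimination of ketone enolates to alkoxymethylene malonates used for 2-pyranones.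

**Step 4**
Reactants: 11 spiro-lactone dienophile; 12 buta-1,3-diene
Product: 13 (5R,8S,9S,10S)-8-acetyl A/B/C tricycle; cyclohex-12-ene ring C cis-fused to the δ-lactone at C8–C9; H9 cis to the C8 acetyl; C11 and C14 on the lactone face that carries C1
Conditions: 12 (10 equiv), ZnCl2 (1.0 equiv), BHT (trace), CH2Cl2, sealed tube, 25 °C
Reagents that add atoms: buta-1,3-diene 12 C=CC=C
Why: In this chelate-activated normal-demand Diels–Alder reaction of a 2-acyl-2-enoate-type dienophile, suprafacial addition makes the B/C fusion cis, and the diene adds to the lactone face bearing the flat C1 carbonyl, anti to the bulky C5 branch of the spiro ring, which sets C8 and C9.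

**Step 5**
Reactants: 13 Diels–Alder adduct
Product: 14 (5R,8S,9S,10S)-C15 tert-butyldimethylsilyl enol ether of 13 [C8–C(OTBS)=CH2]
Conditions: TBSOTf (1.3 equiv), Et3N (2 equiv), CH2Cl2, 0 °C
Reagents that add atoms: tert-butyldimethylsilyl triflate CC(C)(C)[Si](C)(C)OS(=O)(=O)C(F)(F)F
Why: This is soft enolisation with O-silylation, and because C8 is quaternary and neither the ring-A enone nor the lactone has an α-hydrogen, only the terminal enol silane can form and no stereocentre is touched.

**Step 6**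
Reactants: 14 enol silane
Product: 15 (5R,8S,9S,10S,13R)-tetracyclic 15-ketone with a bicyclo[3.2.1]octene C/D unit (C16–C13 bond formed; C11=C12)
Conditions: Pd(OAc)2 (1.05 equiv), DMSO, 45 °C
Reagents that add atoms: none
Why: In this Kende–Saegusa-type Pd(II) cycloalkenylation the palladium enolate at C16 has no β-hydrogen, so it adds 5-exo and syn across C13=C12 and syn β-hydride elimination from C11 releases the alkene, and C13 is fixed because the two-atom bridge can only reach the ring face on which C15 sits.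

**Step 7**
Reactants: 15 bicyclo[3.2.1]octene ketone
Product: 16 (5R,8S,9S,10S,13R)-6-[dimethyl(phenyl)silyl]-17-nor-6,7-seco-ent-kaur-2-ene-1,15-dion-7,20-olide
Conditions: 2-nitrobenzenesulfonohydrazide (5 equiv), Et3N, CH2Cl2, rt
Reagents that add atoms: none
Why: Diimide reduction delivers H2 concertedly to the strained, non-polarised C11=C12 bond and leaves the hindered, electron-poor C2=C3 enone untouched, and no new stereocentre arises.

**Step 8**
Reactants: 16 tetracyclic diketo-lactone; 4 formaldehyde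
Product: 18 (5R,8S,9S,10S,13R,16R)-6-[dimethyl(phenyl)silyl]-17-hydroxy-6,7-seco-ent-kaur-2-ene-1,15-dion-7,20-olide, via lithium enolate 17 (not isolated)
Conditions: LiHMDS (1.1 equiv), THF, −78 °C; 4 in THF (5 equiv), −78 °C, 10 min; AcOH, −78 °C
Reagents that add atoms: formaldehyde 4 C=O
Why: This is an aldol hydroxymethylation in which C16 is the only enolisable carbon of the molecule and formaldehyde approaches the enolate from the exo face (the C14 side) of the bicyclo[3.2.1]octane, giving the exo CH2OH (16R), which is also the thermodynamic epimer.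

**Step 9**
Reactants: 18 silane
Product: 21 (5R,8S,9S,10S,13R,16R)-6,17-dihydroxy-1,15-dioxo-6,7-seco-ent-kaur-2-en-7,20-olide (CNP0505075.1), via acetoxysilane 19 (not isolated), via silyl ether 20 (not isolated)
Conditions: KBr (1.5 equiv), AcOOH (32 % in AcOH), NaOAc, AcOH, 0 °C → rt; aqueous work-up
Reagents that add atoms: peracetic acid CC(=O)OO
Why: In this Fleming–Tamao oxidation ipso-bromodesilylation removes the phenyl group, peracid adds to silicon, and the 1,2-shift of C6 from Si to O forms the C6–O bond; the buffered acidic medium spares the β-hydroxy ketone, the lactone and the electron-poor enone, and no stereocentre is involved.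

**Compound list**
1 | 4,4-dimethylcyclohex-2-en-1-one | CC1(C)C=CC(=O)CC1 | starting material
2 | 4,4-dimethylcyclohexa-2,5-dien-1-one | CC1(C)C=CC(=O)C=C1 | intermediate
3 | (chloromethyl)dimethyl(phenyl)silane | ClC[Si](C)(C)c1ccccc1 | starting material
4 | formaldehyde | C=O | starting material
5 | {[dimethyl(phenyl)silyl]methyl}magnesium chloride | Cl[Mg]C[Si](C)(C)c1ccccc1 | intermediate (not isolated)
6 | chloromagnesium (5S)-dienolate | CC1(C)C=CC(O[Mg]Cl)=C[C@@H]1C[Si](C)(C)c2ccccc2 | intermediate (not isolated)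
7 | (5S,6R)-5-{[dimethyl(phenyl)silyl]methyl}-6-(hydroxymethyl)-4,4-dimethylcyclohex-2-en-1-one | CC1(C)C=CC(=O)[C@@H](CO)[C@@H]1C[Si](C)(C)c2ccccc2 | intermediate
8 | ethyl 2-(ethoxymethylene)-3-oxobutanoate | CCOC=C(C(C)=O)C(=O)OCC | starting material
9 | dilithio O,C-dianion of 7 (C5 R) | CC1(C)C=CC(O[Li])=C(CO[Li])[C@@H]1C[Si](C)(C)c2ccccc2 | intermediate (not isolated)
10 | ethyl 2-acetyl-3-[(1S,6R)-6-{[dimethyl(phenyl)silyl]methyl}-1-(hydroxymethyl)-5,5-dimethyl-2-oxocyclohex-3-en-1-yl]prop-2-enoate (E/Z) | CC1(C)C=CC(=O)[C@@](CO)(C=C(C(C)=O)C(=O)OCC)[C@@H]1C[Si](C)(C)c2ccccc2 | intermediate (not isolated)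
11 | (6S,11R)-4-acetyl-11-{[dimethyl(phenyl)silyl]methyl}-10,10-dimethyl-2-oxaspiro[5.5]undeca-4,8-diene-3,7-dione | CC1(C)C=CC(=O)[C@]2(COC(=O)C(C(C)=O)=C2)[C@@H]1C[Si](C)(C)c3ccccc3 | intermediate
12 | buta-1,3-diene | C=CC=C | starting material
13 | (5R,8S,9S,10S)-8-acetyl A/B/C Diels–Alder adduct (C12=C13) | CC1(C)C=CC(=O)[C@]2(COC(=O)[C@@]3(C(C)=O)CC=CC[C@H]32)[C@@H]1C[Si](C)(C)c4ccccc4 | intermediate
14 | (5R,8S,9S,10S)-C15 TBS enol ether of 13 | CC1(C)C=CC(=O)[C@]2(COC(=O)[C@@]3(C(=C)O[Si](C)(C)C(C)(C)C)CC=CC[C@H]32)[C@@H]1C[Si](C)(C)c4ccccc4 | intermediate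
15 | (5R,8S,9S,10S,13R)-tetracyclic 15-ketone, C11=C12 | CC1(C)C=CC(=O)[C@]2(COC(=O)[C@@]34C[C@@H](C=C[C@H]32)CC4=O)[C@@H]1C[Si](C)(C)c5ccccc5 | intermediate
16 | (5R,8S,9S,10S,13R)-6-[dimethyl(phenyl)silyl]-17-nor-6,7-seco-ent-kaur-2-ene-1,15-dion-7,20-olide | CC1(C)C=CC(=O)[C@]2(COC(=O)[C@@]34C[C@@H](CC[C@H]32)CC4=O)[C@@H]1C[Si](C)(C)c5ccccc5 | intermediate
17 | C15/C16 lithium enolate of 16 | CC1(C)C=CC(=O)[C@]2(COC(=O)[C@@]34C[C@@H](CC[C@H]32)C=C4O[Li])[C@@H]1C[Si](C)(C)c5ccccc5 | intermediate (not isolated)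
18 | (5R,8S,9S,10S,13R,16R)-6-[dimethyl(phenyl)silyl]-17-hydroxy-6,7-seco-ent-kaur-2-ene-1,15-dion-7,20-olide | CC1(C)C=CC(=O)[C@]2(COC(=O)[C@@]34C[C@@H](CC[C@H]32)[C@H](CO)C4=O)[C@@H]1C[Si](C)(C)c5ccccc5 | intermediate
19 | C6 acetoxy(dimethyl)silane | CC1(C)C=CC(=O)[C@]2(COC(=O)[C@@]34C[C@@H](CC[C@H]32)[C@H](CO)C4=O)[C@@H]1C[Si](C)(C)OC(C)=O | intermediate (not isolated)
20 | C6–O silyl ether | CC1(C)C=CC(=O)[C@]2(COC(=O)[C@@]34C[C@@H](CC[C@H]32)[C@H](CO)C4=O)[C@@H]1CO[Si](C)(C)OC(C)=O | intermediate (not isolated)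
21 | (5R,8S,9S,10S,13R,16R)-6,17-dihydroxy-1,15-dioxo-6,7-seco-ent-kaur-2-en-7,20-olide | CC1(C)C=CC(=O)[C@]2(COC(=O)[C@@]34C[C@@H](CC[C@H]32)[C@H](CO)C4=O)[C@@H]1CO | target

**Step count**
The route has 9 steps in total, and the longest linear sequence is also 9 steps (1 → 21).

**Steps most likely to fail**

Step 2. The risks are the enantioselectivity and the 1,4-selectivity of a silylmethyl Grignard reagent at a neopentyl β-carbon. The fallback sets out from 2. The same addition/aldol sequence is run with achiral CuI·2LiCl (10 mol %) and gives the racemic trans-hydroxy ketone F1. This is resolved by preparative chiral SFC. The (5R,6S)-antipode F2 is set aside, and the (5S,6R)-enantiomer is 7, where the route is rejoined.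

Step 3 (the proposed new step). The risks are O-attack instead of C-attack by the dianion, proton transfer from the acetyl group of 8, and retro-aldol scrambling of C10. The fallback uses known chemistry and sets out from 7.
- TBSCl/imidazole gives the silyl ether F3.
- LDA (1.1 equiv, THF, −78 °C) gives the lithium dienolate F4.
- F4 undergoes the established enolate addition–elimination with 8 to give the C-alkenylated silyl ether F5.
- HF·pyridine frees the alcohol 10, and TsOH in warm toluene lactonises it to 11, where the route is rejoined.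

Step 6. The risks are insertion of a Pd enolate into an internal ring alkene and 5-exo versus 6-endo closure. The fallback sets out from 13.
- Diimide saturates C12=C13 to give the cyclohexane methyl ketone F6.
- LiHMDS gives the lithium enolate F7, and trifluoroethyl trifluoroacetate converts it into the trifluoroacetyl diketone F8.
- Mesyl azide/Et3N (detrifluoroacetylative diazo transfer) gives the diazoketone F9.
- Rh2(esp)2-catalysed 1,5-C–H insertion of the carbenoid into the axial C13–H bond closes ring D and gives 16, where the route is rejoined. Compounds 14 and 15 are bypassed.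

**Further compounds**
F1 | step 2 | rac-trans-5-{[dimethyl(phenyl)silyl]methyl}-6-(hydroxymethyl)-4,4-dimethylcyclohex-2-en-1-one | CC1(C)C=CC(=O)C(CO)C1C[Si](C)(C)c2ccccc2
F2 | step 2 | (5R,6S)-5-{[dimethyl(phenyl)silyl]methyl}-6-(hydroxymethyl)-4,4-dimethylcyclohex-2-en-1-one | CC1(C)C=CC(=O)[C@H](CO)[C@H]1C[Si](C)(C)c2ccccc2
F3 | step 3 | (5S,6R)-6-{[(tert-butyldimethylsilyl)oxy]methyl}-5-{[dimethyl(phenyl)silyl]methyl}-4,4-dimethylcyclohex-2-en-1-one | CC1(C)C=CC(=O)[C@@H](CO[Si](C)(C)C(C)(C)C)[C@@H]1C[Si](C)(C)c2ccccc2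
F4 | step 3 | lithium dienolate of F3 | CC1(C)C=CC(O[Li])=C(CO[Si](C)(C)C(C)(C)C)[C@@H]1C[Si](C)(C)c2ccccc2
F5 | step 3 | O-TBS ether of 10 (C10 S, C5 R; E/Z) | CC1(C)C=CC(=O)[C@@](CO[Si](C)(C)C(C)(C)C)(C=C(C(C)=O)C(=O)OCC)[C@@H]1C[Si](C)(C)c2ccccc2
F6 | step 6 | (5R,8S,9S,10S)-12,13-dihydro-13 | CC1(C)C=CC(=O)[C@]2(COC(=O)[C@@]3(C(C)=O)CCCC[C@H]32)[C@@H]1C[Si](C)(C)c4ccccc4
F7 | step 6 | lithium enolate of F6 | CC1(C)C=CC(=O)[C@]2(COC(=O)[C@@]3(C(=C)O[Li])CCCC[C@H]32)[C@@H]1C[Si](C)(C)c4ccccc4
F8 | step 6 | C16-trifluoroacetyl derivative of F6 | CC1(C)C=CC(=O)[C@]2(COC(=O)[C@@]3(C(=O)CC(=O)C(F)(F)F)CCCC[C@H]32)[C@@H]1C[Si](C)(C)c4ccccc4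
F9 | step 6 | C16 diazoketone | CC1(C)C=CC(=O)[C@]2(COC(=O)[C@@]3(C(=O)C=[N+]=[N-])CCCC[C@H]32)[C@@H]1C[Si](C)(C)c4ccccc4
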